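**Retrosynthetic overview**
1. Stephaflavone B ⇐ its O-benzyl 5,5'-di-O-methyl ether: BCl3 cleaves the two peri methyl ethers (O5, O5') and the benzyl ether; the 7-, 7'- and 4'-methoxy groups stay.
2. Feature: in pyranone ring C' of the 3-linked flavone (primed atoms), C3' lies between C4'=O and the enol-ether carbon C2', so it is the central carbon of a masked 1,3-diketone. Opening ring C' at O1'–C2' and C2'–C3' turns the crowded C6–C3' bond into the benzylic C6–CH2 bond of an ortho-aroyloxy deoxybenzoin.
3. That ester ⇐ 2-hydroxy-4,6-dimethoxyphenyl flavon-6-ylmethyl ketone + 4-(benzyloxy)benzoyl chloride (ring B'); the ketone ⇐ flavon-6-ylacetic acid + 3,5-dimethoxyphenol (ring A') by Friedel–Crafts acylation.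
4. The acid ⇐ apigenin 7,4'-dimethyl ether: 5-O-allyl ether, Claisen shift to C6 (the only free ortho position), O-methylation, alkene cleavage.
5. Ring order: rings A, B and C of the 6-linked flavone are bought intact, rings A' and B' come with the phenol and the acid chloride, and ring C' is the only ring formed (step 8).

Key step: step 8

Assumption: the target is drawn without a descriptor for the hindered C6–C3' axis, so no axial control is attempted and the compound is taken as the racemate about that axis.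

**Route**

Step 1
Reactants: 1 apigenin 7,4'-dimethyl ether (5-hydroxy-7-methoxy-2-(4-methoxyphenyl)chromen-4-one)
Product: 2 5-(allyloxy)-7-methoxy-2-(4-methoxyphenyl)chromen-4-one
Conditions: allyl bromide, K2CO3, DMF, 60 °C
Reagents that add atoms: allyl bromide, C=CCBr
Why: Williamson ether synthesis; the 5-hydroxyl is the only acidic group, and carbonate in warm DMF loosens its hydrogen bond to the C4 carbonyl enough for SN2 attack on the allylic bromide.

Step 2
Reactants: 2 5-(allyloxy)-7-methoxy-2-(4-methoxyphenyl)chromen-4-one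
Product: 3 6-allyl-5-hydroxy-7-methoxy-2-(4-methoxyphenyl)chromen-4-one
Conditions: N,N-diethylaniline, 200 °C, argon
Reagents that add atoms: none
Why: Aromatic Claisen rearrangement; of the two positions ortho to O5 one is the ring-fusion carbon C4a, so the [3,3] shift can deliver the allyl group only to C6, and tautomerisation of the dienone restores the chelated phenol.

Step 3
Reactants: 3 6-allyl-5-hydroxy-7-methoxy-2-(4-methoxyphenyl)chromen-4-one
Product: 4 6-allyl-5,7-dimethoxy-2-(4-methoxyphenyl)chromen-4-one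
Conditions: Me2SO4, K2CO3, acetone, reflux
Reagents that add atoms: dimethyl sulfate, COS(=O)(=O)OC
Why: Williamson O-methylation under the forcing conditions that are standard for the chelated 5-hydroxyl of flavones; no other nucleophilic site is present.

Step 4
Reactants: 4 6-allyl-5,7-dimethoxy-2-(4-methoxyphenyl)chromen-4-one
Product: 6 2-[5,7-dimethoxy-2-(4-methoxyphenyl)-4-oxochromen-6-yl]acetaldehyde, via vicinal diol 5 (not isolated)
Conditions: OsO4 (cat.), NaIO4, 2,6-lutidine, dioxane/H2O 3:1, rt
Reagents that add atoms: osmium tetroxide, O=[Os](=O)(=O)=O; sodium metaperiodate NaIO4 (restores the OsO4), [Na+].[O-]I(=O)(=O)=O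
Why: Lemieux–Johnson oxidation; OsO4 dihydroxylates the isolated terminal alkene far faster than the electron-poor conjugated C2=C3 bond of the pyranone, and NaIO4 cleaves diol 5 to the aldehyde while regenerating OsO4, with 2,6-lutidine suppressing over-oxidation.

Step 5
Reactants: 6 2-[5,7-dimethoxy-2-(4-methoxyphenyl)-4-oxochromen-6-yl]acetaldehyde
Product: 7 2-[5,7-dimethoxy-2-(4-methoxyphenyl)-4-oxochromen-6-yl]acetic acid
Conditions: NaClO2, NaH2PO4, 2-methyl-2-butene, t-BuOH/THF/H2O, 0 °C → rt
Reagents that add atoms: sodium chlorite NaClO2, [Na+].[O-]Cl=O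
Why: Pinnick oxidation; buffered chlorous acid converts the enolisable arylacetaldehyde to the acid, and 2-methyl-2-butene traps the hypochlorous acid that would otherwise chlorinate the methoxy-rich rings.

Step 6
Reactants: 7 2-[5,7-dimethoxy-2-(4-methoxyphenyl)-4-oxochromen-6-yl]acetic acid; 8 3,5-dimethoxyphenol
Product: 9 6-[2-(2-hydroxy-4,6-dimethoxyphenyl)-2-oxoethyl]-5,7-dimethoxy-2-(4-methoxyphenyl)chromen-4-one
Conditions: BF3·OEt2 (neat), 80 °C; then aq. NaOAc
Reagents that add atoms: none
Why: Friedel–Crafts acylation of a phloroglucinol-type ring by the BF3-activated acid (the standard deoxybenzoin synthesis), with any aryl ester formed first re-entering by Fries-type transfer; acylation next to the hydroxyl should be favoured because boron bridges the phenol oxygen and the new carbonyl, and the less polar chelated ortho isomer is separable from any para isomer.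

Step 7
Reactants: 9 6-[2-(2-hydroxy-4,6-dimethoxyphenyl)-2-oxoethyl]-5,7-dimethoxy-2-(4-methoxyphenyl)chromen-4-one; 10 4-(benzyloxy)benzoyl chloride
Product: 11 2-{2-[5,7-dimethoxy-2-(4-methoxyphenyl)-4-oxochromen-6-yl]acetyl}-3,5-dimethoxyphenyl 4-(benzyloxy)benzoate
Conditions: Et3N, DMAP (cat.), CH2Cl2, 0 °C → rt
Reagents that add atoms: none
Why: DMAP-catalysed esterification (nucleophilic catalysis through the N-acylpyridinium ion) of the only hydroxyl; the amine base is too weak to enolise the CH2, so C-acylation should not compete.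

Step 8
Reactants: 11 2-{2-[5,7-dimethoxy-2-(4-methoxyphenyl)-4-oxochromen-6-yl]acetyl}-3,5-dimethoxyphenyl 4-(benzyloxy)benzoate
Product: 14 6-{2-[4-(benzyloxy)phenyl]-5,7-dimethoxy-4-oxochromen-3-yl}-5,7-dimethoxy-2-(4-methoxyphenyl)chromen-4-one, via 1,3-diketone 12 (not isolated), via cyclic hemiketal 13 (not isolated)
Conditions: LiN(SiMe3)2 (2.5 equiv), THF, −78 → 0 °C; AcOH; then p-TsOH·H2O (cat.), toluene, 110 °C (Dean–Stark)
Reagents that add atoms: none
Why: LiN(SiMe3)2 removes a proton from the only enolisable position, the CH2 between the aryl ketone and C6, and the enolate carbon adds to the neighbouring ester carbonyl through a six-membered cyclic alkoxide that collapses to the phenoxide of 1,3-diketone 12 (Baker–Venkataraman rearrangement, new C2'–C3' bond). After acidification the freed phenol adds to the 4-benzyloxybenzoyl carbonyl in a 6-exo-trig closure to hemiketal 13, and acid-catalysed loss of water gives pyranone ring C' of 14; this is the usual passage from 2-aroyloxydeoxybenzoins to 2,3-diarylchromones. No stereocentre remains, since the methine of 12 and both centres of 13 are erased on dehydration and the C6–C3' axis is formed without control. The step needs carbon rather than oxygen acylation and no ester cleavage: transfer to the enolate oxygen also runs through a six-membered ring but is reversible, whereas the C-acyl product is taken out of the equilibrium as its β-diketonate by the second equivalent of base, and the non-nucleophilic amide in dry THF leaves the ester intact. The crowded C6–C3' bond is not made here; it has been present as an unstrained benzylic bond since step 2.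

Step 9
Reactants: 14 6-{2-[4-(benzyloxy)phenyl]-5,7-dimethoxy-4-oxochromen-3-yl}-5,7-dimethoxy-2-(4-methoxyphenyl)chromen-4-one
Product: 15 stephaflavone B (5-hydroxy-6-[5-hydroxy-2-(4-hydroxyphenyl)-7-methoxy-4-oxochromen-3-yl]-7-methoxy-2-(4-methoxyphenyl)chromen-4-one)
Conditions: BCl3 (excess), pentamethylbenzene, CH2Cl2, −78 → 0 °C; MeOH/H2O work-up
Reagents that add atoms: none
Why: Lewis-acid ether cleavage under chelation control; BCl3 bound to each C4 carbonyl delivers chloride to the adjacent peri methyl group through a six-membered boron chelate and also ionises the benzyl ether (cation trapped by pentamethylbenzene), while the non-chelated 7-, 7'- and 4'-methoxy groups should not be cleaved at or below 0 °C.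

**Compound list**
1 | apigenin 7,4'-dimethyl ether (5-hydroxy-7-methoxy-2-(4-methoxyphenyl)chromen-4-one) | COc1ccc(-c2cc(=O)c3c(O)cc(OC)cc3o2)cc1 | starting material
2 | 5-(allyloxy)-7-methoxy-2-(4-methoxyphenyl)chromen-4-one | COc1ccc(-c2cc(=O)c3c(OCC=C)cc(OC)cc3o2)cc1 | intermediate
3 | 6-allyl-5-hydroxy-7-methoxy-2-(4-methoxyphenyl)chromen-4-one | COc1ccc(-c2cc(=O)c3c(O)c(CC=C)c(OC)cc3o2)cc1 | intermediate
4 | 6-allyl-5,7-dimethoxy-2-(4-methoxyphenyl)chromen-4-one | COc1ccc(-c2cc(=O)c3c(OC)c(CC=C)c(OC)cc3o2)cc1 | intermediate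
5 | 6-(2,3-dihydroxypropyl)-5,7-dimethoxy-2-(4-methoxyphenyl)chromen-4-one (racemic, not isolated) | COc1ccc(-c2cc(=O)c3c(OC)c(CC(O)CO)c(OC)cc3o2)cc1 | intermediate
6 | 2-[5,7-dimethoxy-2-(4-methoxyphenyl)-4-oxochromen-6-yl]acetaldehyde | COc1ccc(-c2cc(=O)c3c(OC)c(CC=O)c(OC)cc3o2)cc1 | intermediate
7 | 2-[5,7-dimethoxy-2-(4-methoxyphenyl)-4-oxochromen-6-yl]acetic acid | COc1ccc(-c2cc(=O)c3c(OC)c(CC(=O)O)c(OC)cc3o2)cc1 | intermediate
8 | 3,5-dimethoxyphenol | COc1cc(O)cc(OC)c1 | starting material
9 | 6-[2-(2-hydroxy-4,6-dimethoxyphenyl)-2-oxoethyl]-5,7-dimethoxy-2-(4-methoxyphenyl)chromen-4-one | COc1ccc(-c2cc(=O)c3c(OC)c(CC(=O)c4c(O)cc(OC)cc4OC)c(OC)cc3o2)cc1 | intermediate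
10 | 4-(benzyloxy)benzoyl chloride | O=C(Cl)c1ccc(OCc2ccccc2)cc1 | starting material
11 | 2-{2-[5,7-dimethoxy-2-(4-methoxyphenyl)-4-oxochromen-6-yl]acetyl}-3,5-dimethoxyphenyl 4-(benzyloxy)benzoate | COc1ccc(-c2cc(=O)c3c(OC)c(CC(=O)c4c(OC)cc(OC)cc4OC(=O)c4ccc(OCc5ccccc5)cc4)c(OC)cc3o2)cc1 | intermediate
12 | 1-[4-(benzyloxy)phenyl]-2-[5,7-dimethoxy-2-(4-methoxyphenyl)-4-oxochromen-6-yl]-3-(2-hydroxy-4,6-dimethoxyphenyl)propane-1,3-dione (racemic, in equilibrium with its enols, not isolated) | COc1ccc(-c2cc(=O)c3c(OC)c(C(C(=O)c4c(O)cc(OC)cc4OC)C(=O)c4ccc(OCc5ccccc5)cc4)c(OC)cc3o2)cc1 | intermediate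
13 | 2-[4-(benzyloxy)phenyl]-3-[5,7-dimethoxy-2-(4-methoxyphenyl)-4-oxochromen-6-yl]-2-hydroxy-5,7-dimethoxychroman-4-one (racemic mixture of diastereomers, not isolated) | COc1ccc(-c2cc(=O)c3c(OC)c(C4C(=O)c5c(OC)cc(OC)cc5OC4(O)c4ccc(OCc5ccccc5)cc4)c(OC)cc3o2)cc1 | intermediate
14 | 6-{2-[4-(benzyloxy)phenyl]-5,7-dimethoxy-4-oxochromen-3-yl}-5,7-dimethoxy-2-(4-methoxyphenyl)chromen-4-one | COc1ccc(-c2cc(=O)c3c(OC)c(-c4c(-c5ccc(OCc6ccccc6)cc5)oc5cc(OC)cc(OC)c5c4=O)c(OC)cc3o2)cc1 | intermediate
15 | stephaflavone B | COc1ccc(-c2cc(=O)c3c(O)c(-c4c(-c5ccc(O)cc5)oc5cc(OC)cc(O)c5c4=O)c(OC)cc3o2)cc1 | target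

**Step count and risks**

Total step count: 9. Longest linear sequence: 9 steps (1 → 15).

Steps most likely to fail:

1. Step 8 (key step). The acyl transfer may stall or revert at the hindered enolate, the ester may be cleaved back to the phenol, or the crowded diketone may lose an aroyl group by retro-Claisen cleavage faster than it closes during the acid treatment. Fallback, setting out from 9 and coming back at 14: the C2'–C3' bond is made by condensation with an aldehyde instead of by acyl transfer. Deoxybenzoin 9 is heated with 4-(benzyloxy)benzaldehyde and piperidine in EtOH, which should give the α-(flavon-6-yl)-2'-hydroxychalcone F1 (alkene geometry not controlled). F1 closes in the same flask by oxa-Michael addition to the 2,3-diarylchroman-4-one F2 (racemic cis/trans mixture, both centres erased next). Dehydrogenation of F2 with DDQ in dioxane at 100 °C gives 14.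

2. Step 6. Acylation may occur para to the hydroxyl, and hot BF3·OEt2 may remove the chelated 5-methyl ether or induce lactonisation of the resulting phenol onto the acid. Fallback, setting out from 6 and coming back at 9: a Houben–Hoesch acylation with a nitrile at 0 °C replaces the hot Lewis-acid acylation. Aldehyde 6 is converted with NH2OH·HCl/NaOAc in EtOH to the oxime F3 (E/Z mixture), which is dehydrated with Ac2O at 120 °C to 2-[5,7-dimethoxy-2-(4-methoxyphenyl)-4-oxochromen-6-yl]acetonitrile F4. F4 and 8 are treated with ZnCl2 and HCl gas in Et2O/dioxane at 0 °C to give the ketiminium chloride F5, which is hydrolysed in water at 80 °C to 9.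

3. Step 2. At 200 °C the allyl ether may cleave back to the phenol, the allylphenol may cyclise onto its alkene, or the alkene may shift into conjugation. Fallback, setting out from 1 and coming back at 4: the allyl group is attached by cross-coupling instead of by sigmatropic shift. Flavone 1 is iodinated at C6 under direction of the free 5-hydroxyl with benzyltrimethylammonium dichloroiodate and CaCO3 in CH2Cl2/MeOH to give 5-hydroxy-6-iodo-7-methoxy-2-(4-methoxyphenyl)chromen-4-one F6. O-Methylation (Me2SO4, K2CO3, acetone, reflux) gives 6-iodo-5,7-dimethoxy-2-(4-methoxyphenyl)chromen-4-one F7. Stille coupling of F7 with allyltributylstannane and Pd(PPh3)4 (zerovalent palladium) in DMF at 90 °C gives 4.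

**Further compounds**
F1 | step 8 | 3-[4-(benzyloxy)phenyl]-2-[5,7-dimethoxy-2-(4-methoxyphenyl)-4-oxochromen-6-yl]-1-(2-hydroxy-4,6-dimethoxyphenyl)prop-2-en-1-one (alkene geometry not defined) | COc1ccc(-c2cc(=O)c3c(OC)c(C(=Cc4ccc(OCc5ccccc5)cc4)C(=O)c4c(O)cc(OC)cc4OC)c(OC)cc3o2)cc1
F2 | step 8 | 2-[4-(benzyloxy)phenyl]-3-[5,7-dimethoxy-2-(4-methoxyphenyl)-4-oxochromen-6-yl]-5,7-dimethoxychroman-4-one (racemic cis/trans mixture) | COc1ccc(-c2cc(=O)c3c(OC)c(C4C(=O)c5c(OC)cc(OC)cc5OC4c4ccc(OCc5ccccc5)cc4)c(OC)cc3o2)cc1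
F3 | step 6 | 2-[5,7-dimethoxy-2-(4-methoxyphenyl)-4-oxochromen-6-yl]acetaldehyde oxime (E/Z mixture) | COc1ccc(-c2cc(=O)c3c(OC)c(CC=NO)c(OC)cc3o2)cc1
F4 | step 6 | 2-[5,7-dimethoxy-2-(4-methoxyphenyl)-4-oxochromen-6-yl]acetonitrile | COc1ccc(-c2cc(=O)c3c(OC)c(CC#N)c(OC)cc3o2)cc1
F5 | step 6 | 2-[5,7-dimethoxy-2-(4-methoxyphenyl)-4-oxochromen-6-yl]-1-(2-hydroxy-4,6-dimethoxyphenyl)ethaniminium chloride | COc1ccc(-c2cc(=O)c3c(OC)c(CC(=[NH2+])c4c(O)cc(OC)cc4OC)c(OC)cc3o2)cc1.[Cl-]
F6 | step 2 | 5-hydroxy-6-iodo-7-methoxy-2-(4-methoxyphenyl)chromen-4-one | COc1ccc(-c2cc(=O)c3c(O)c(I)c(OC)cc3o2)cc1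
F7 | step 2 | 6-iodo-5,7-dimethoxy-2-(4-methoxyphenyl)chromen-4-one | COc1ccc(-c2cc(=O)c3c(OC)c(I)c(OC)cc3o2)cc1
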